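With ent-kaurane numbering, the target is cut at C13–C14 and C8–C7 of the bicyclo[3.2.1]octane. Its β,γ-unsaturated ketone C12(=O)–C13–C16(=C17) is the imprint of an enone–allene [2+2] photoadduct, so the precursor of the key step is a strained bicyclo[3.2.0]heptanone: cyclopentanone C12–C13–C8–C9–C11 fused to a methylenecyclobutane, with an iodomethyl group (C14) on C8 and ring A already on C9. One radical chain operation opens the C8–C13 cyclobutane bond, re-closes C13–C14 across the resulting seven-membered ring (five-membered ring becomes six-membered ring C; ring D forms) and carbonylates the bridgehead C8 radical to the C7 aldehyde.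

Key step: step 13

Numbering remark: ent-kaurane numbers are used throughout (ring A = C1–C5, C10; ring C = C8, C9, C11–C14; ring D = C8, C14, C13, C16, C15; C6 and C19 are the acid carbons, C7 the formyl carbon).

Assumption: in step 2 the (R,R)-ligand is taken to expose the Si face of the imide α-carbon, as with simpler acryloyl imides; if the sense is opposite, the (S,S)-ligand is used.

Step 1
Reactants: 1 (E)-4-(tert-butoxy)-4-oxobut-2-enoic acid; 2 1,3-oxazolidin-2-one
Product: 4 tert-butyl (E)-4-oxo-4-(2-oxo-1,3-oxazolidin-3-yl)but-2-enoate, via mixed pivalic anhydride 3 (not isolated)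
Conditions: PivCl, Et3N, THF, −20 °C; then 2, LiCl, rt
Reagents that add atoms: pivaloyl chloride, CC(C)(C)C(=O)Cl (atoms kept only in intermediate 3)
Why: Mixed-anhydride N-acylation of the oxazolidinone should give the two-point-binding fumarate imide needed for chelation-controlled catalysis, the tert-butyl ester being inert.

Step 2
Reactants: 4 tert-butyl (E)-4-oxo-4-(2-oxo-1,3-oxazolidin-3-yl)but-2-enoate; 5 (E)-penta-1,3-diene
Product: 6 tert-butyl (1S,5S,6S)-5-methyl-6-(2-oxo-1,3-oxazolidine-3-carbonyl)cyclohex-3-ene-1-carboxylate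
Conditions: [Cu((R,R)-tBu-box)](SbF6)2 (10 mol %; tBu-box = 2,2′-(propane-2,2-diyl)bis[(4R)-4-tert-butyl-4,5-dihydrooxazole]), CH2Cl2, −20 °C to rt
Reagents that add atoms: none
Why: Copper–bis(oxazoline)-catalysed Diels–Alder reaction in which the chelated imide directs the diene "ortho" and endo, so the methyl-bearing terminus should bond to the Si face of the imide α-carbon (sets C5, with C10–Me cis to the imide and C4 trans from the E-alkene).

Step 3
Reactants: 6 tert-butyl (1S,5S,6S)-5-methyl-6-(2-oxo-1,3-oxazolidine-3-carbonyl)cyclohex-3-ene-1-carboxylate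
Product: 8 (1S,2S,6S)-6-(tert-butoxycarbonyl)-2-methylcyclohex-3-ene-1-carboxylic acid, via peroxy acid 7 (not isolated)
Conditions: LiOH, H2O2 (30 %), THF/H2O, 0 °C; then Na2SO3
Reagents that add atoms: hydrogen peroxide, OO
Why: Hydroperoxide attacks the exocyclic imide carbonyl selectively (standard oxazolidinone cleavage), which should free the C6 acid without touching the tert-butyl ester or C5.

Step 4
Reactants: 8 (1S,2S,6S)-6-(tert-butoxycarbonyl)-2-methylcyclohex-3-ene-1-carboxylic acid
Product: 9 (1S,2S,6R)-6-(tert-butoxycarbonyl)-2,6-dimethylcyclohex-3-ene-1-carboxylic acid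
Conditions: LiN(iPr)2 (LDA, 2.2 equiv), THF, −78 to −20 °C; MeI
Reagents that add atoms: iodomethane, CI
Why: In the carboxylate/ester-enolate dianion only C4 is enolised, and C-methylation anti to the neighbouring C5 carboxylate should place the new methyl trans to C6, so the C19 ester becomes cis to C6 (quaternary C4).

Step 5
Reactants: 9 (1S,2S,6R)-6-(tert-butoxycarbonyl)-2,6-dimethylcyclohex-3-ene-1-carboxylic acid
Product: 10 di-tert-butyl (1R,2S,3S)-1,3-dimethylcyclohex-4-ene-1,2-dicarboxylate
Conditions: tert-butyl 2,2,2-trichloroacetimidate, BF3·OEt2 (cat.), cyclohexane/CH2Cl2, rt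
Reagents that add atoms: tert-butyl 2,2,2-trichloroacetimidate, CC(C)(C)OC(=N)C(Cl)(Cl)Cl
Why: Acid-catalysed O-alkylation by a tert-butyl cation donor esterifies the hindered acid without base, so C5 cannot epimerise.

Step 6
Reactants: 10 di-tert-butyl (1R,2S,3S)-1,3-dimethylcyclohex-4-ene-1,2-dicarboxylate
Product: 11 di-tert-butyl (1R,2S)-1,3-dimethylcyclohex-3-ene-1,2-dicarboxylate
Conditions: RuHCl(CO)(PPh3)3 (5 mol %), toluene, 100 °C
Reagents that add atoms: none
Why: Metal-hydride addition–elimination (olefin isomerisation) should move the double bond to the trisubstituted C10=C1 position and stop there, because further migration needs a tertiary alkyl–ruthenium intermediate; the C10 centre is erased on purpose.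

Step 7
Reactants: 11 di-tert-butyl (1R,2S)-1,3-dimethylcyclohex-3-ene-1,2-dicarboxylate; 12 (R)-4-[(tert-butyldimethylsilyl)oxy]cyclopent-2-en-1-one
Product: 13 di-tert-butyl (1R,2S,3S)-3-[(1S,2R)-2-[(tert-butyldimethylsilyl)oxy]-4-oxocyclopentyl]-1,3-dimethylcyclohexane-1,2-dicarboxylate
Conditions: Fe(acac)3 (30 mol %), PhSiH3, EtOH/(CH2OH)2, 60 °C (12 in threefold excess)
Reagents that add atoms: none
Why: Iron-hydride hydrogen-atom transfer to C1 gives the tertiary C10 radical, whose Giese addition to the enone should occur anti to the OTBS group (sets C9) and through the radical face trans to the C5 ester and remote from the axial C4 ester (sets quaternary C10, C20 cis to C19).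

Step 8
Reactants: 13 di-tert-butyl (1R,2S,3S)-3-[(1S,2R)-2-[(tert-butyldimethylsilyl)oxy]-4-oxocyclopentyl]-1,3-dimethylcyclohexane-1,2-dicarboxylate
Product: 14 di-tert-butyl (1R,2S,3S)-1,3-dimethyl-3-[(1R)-4-oxocyclopent-2-en-1-yl]cyclohexane-1,2-dicarboxylate
Conditions: DBU, CH2Cl2, 0 °C to rt
Reagents that add atoms: none
Why: E1cB loss of silanolate from the β-silyloxy ketone should give the C13=C8 cyclopentenone while the γ-stereocentre C9 is kept.

Step 9
Reactants: 14 di-tert-butyl (1R,2S,3S)-1,3-dimethyl-3-[(1R)-4-oxocyclopent-2-en-1-yl]cyclohexane-1,2-dicarboxylate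
Product: 16 di-tert-butyl (1R,2S,3S)-3-[2-{[dimethyl(propan-2-yloxy)silyl]methyl}-4-oxocyclopent-2-en-1-yl]-1,3-dimethylcyclohexane-1,2-dicarboxylate (C9 as in 14), via trimethylsilyl enol ether 15 (not isolated)
Conditions: (iPrO)Me2SiCH2MgCl, CuI (10 mol %), TMSCl, THF, −78 °C; then Pd(OAc)2, MeCN, rt
Reagents that add atoms: (isopropoxydimethylsilyl)methylmagnesium chloride, CC(C)O[Si](C)(C)C[Mg]Cl; chlorotrimethylsilane, C[Si](C)(C)Cl (atoms kept only in intermediate 15)
Why: Copper-catalysed conjugate addition of the hydroxymethyl-anion equivalent (trans to the C9 substituent) with silyl trapping, then Saegusa–Ito oxidation of the enol silane, should restore the enone with C14 on C8; the transient C8 centre is erased.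

Step 10
Reactants: 16 di-tert-butyl (1R,2S,3S)-3-[2-{[dimethyl(propan-2-yloxy)silyl]methyl}-4-oxocyclopent-2-en-1-yl]-1,3-dimethylcyclohexane-1,2-dicarboxylate
Product: 17 di-tert-butyl (1R,2S,3S)-3-[5-{[dimethyl(propan-2-yloxy)silyl]methyl}-7-methylidene-2-oxobicyclo[3.2.0]heptan-4-yl]-1,3-dimethylcyclohexane-1,2-dicarboxylate (cis-fused, cyclobutane anti to ring A)
Conditions: allene (excess), hν (350 nm, Pyrex), CH2Cl2, −78 °C
Reagents that add atoms: propa-1,2-diene (allene), C=C=C
Why: Triplet enone–allene [2+2] photocycloaddition with the head-to-head regiochemistry usual for cyclopentenones should put the central allene carbon C16 on the α-carbon C13 and C15 on C8; only this regiochemistry is carried forward, the two new centres being erased in step 13.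

Step 11
Reactants: 17 di-tert-butyl (1R,2S,3S)-3-[5-{[dimethyl(propan-2-yloxy)silyl]methyl}-7-methylidene-2-oxobicyclo[3.2.0]heptan-4-yl]-1,3-dimethylcyclohexane-1,2-dicarboxylate
Product: 18 di-tert-butyl (1R,2S,3S)-3-[5-(hydroxymethyl)-7-methylidene-2-oxobicyclo[3.2.0]heptan-4-yl]-1,3-dimethylcyclohexane-1,2-dicarboxylate
Conditions: KF, KHCO3, H2O2 (30 %), THF/MeOH, rt
Reagents that add atoms: hydrogen peroxide, OO
Why: Tamao–Kumada oxidation turns the alkoxysilane C–Si bond into C–OH under conditions that should leave the ketone, the 1,1-disubstituted alkene and the tert-butyl esters alone.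

Step 12
Reactants: 18 di-tert-butyl (1R,2S,3S)-3-[5-(hydroxymethyl)-7-methylidene-2-oxobicyclo[3.2.0]heptan-4-yl]-1,3-dimethylcyclohexane-1,2-dicarboxylate
Product: 19 di-tert-butyl (1R,2S,3S)-3-[5-(iodomethyl)-7-methylidene-2-oxobicyclo[3.2.0]heptan-4-yl]-1,3-dimethylcyclohexane-1,2-dicarboxylate
Conditions: PPh3, I2, imidazole, toluene, 80 °C
Reagents that add atoms: iodine, II
Why: Appel-type iodination (alkoxyphosphonium displaced by iodide) of the neopentyl-type primary carbinol, a conversion used for cyclobutylcarbinols of [2+2] adducts before radical fragmentation.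

Step 13
Reactants: 19 di-tert-butyl (1R,2S,3S)-3-[5-(iodomethyl)-7-methylidene-2-oxobicyclo[3.2.0]heptan-4-yl]-1,3-dimethylcyclohexane-1,2-dicarboxylate
Product: 20 di-tert-butyl (1R,2S,3S)-3-[(1R,4S,5R)-5-formyl-7-methylidene-2-oxobicyclo[3.2.1]octan-4-yl]-1,3-dimethylcyclohexane-1,2-dicarboxylate
Conditions: (TMS)3SiH, AIBN (cat.), CO (80 atm), benzene (0.01 M), 80 °C
Reagents that add atoms: carbon monoxide, [C-]#[O+]
Why: Proposed new method: the silyl radical abstracts iodine, the cyclobutylcarbinyl radical at C14 cleaves the strained C8–C13 bond to an α-keto, allyl-stabilised C13 radical, this radical adds across the ring to the new exocyclic C8=C14 alkene, and the bridgehead C8 radical is carbonylated and reduced to the aldehyde; the closest known types are the radical fragmentation of [2+2]-adduct iodides to ring-enlarged ketones and the free-radical formylation of bridgehead iodides under CO. Ring C closes by a 6-endo-trig transannular attack of C13 on C14, the same bond completing five-membered ring D, so the former five-membered ring C12–C13–C8–C9–C11 gains C14. C13 and C8 are set together by the one-carbon bridge; their sense relative to C9 should be controlled by ring A staying pseudo-equatorial on the cycloheptenone (anti to C15), and the formyl group enters the only free bridgehead valence. The step needs cleavage of C8–C13 rather than C8–C15, which the doubly stabilised C13 radical should secure, and CO capture before hydrogen transfer, which the slow hydrogen donor, high dilution and CO pressure should secure.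

Step 14
Reactants: 20 di-tert-butyl (1R,2S,3S)-3-[(1R,4S,5R)-5-formyl-7-methylidene-2-oxobicyclo[3.2.1]octan-4-yl]-1,3-dimethylcyclohexane-1,2-dicarboxylate
Product: 21 (1R,2S,3S)-3-[(1R,4S,5R)-5-formyl-7-methylidene-2-oxobicyclo[3.2.1]octan-4-yl]-1,3-dimethylcyclohexane-1,2-dicarboxylic acid (7,12-dioxo-6,7-seco-ent-kaur-16-ene-6,19-dioic acid, CNP0320711.1)
Conditions: TFA, CH2Cl2, 0 °C
Reagents that add atoms: none
Why: Acidolysis of both tert-butyl esters by the alkyl–oxygen (tert-butyl cation) pathway is insensitive to the hindrance at C4 and, at 0 °C, should leave the aldehyde, the ketone, C5–H and the exocyclic alkene intact.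

Compound list
1 | (E)-4-(tert-butoxy)-4-oxobut-2-enoic acid (fumaric acid mono-tert-butyl ester) | CC(C)(C)OC(=O)/C=C/C(=O)O | starting material
2 | 1,3-oxazolidin-2-one | O=C1NCCO1 | starting material
3 | tert-butyl (E)-4-oxo-4-(pivaloyloxy)but-2-enoate (mixed anhydride) | CC(C)(C)OC(=O)/C=C/C(=O)OC(=O)C(C)(C)C | intermediate (not isolated)
4 | tert-butyl (E)-4-oxo-4-(2-oxo-1,3-oxazolidin-3-yl)but-2-enoate | CC(C)(C)OC(=O)/C=C/C(=O)N1CCOC1=O | intermediate
5 | (E)-penta-1,3-diene | C/C=C/C=C | starting material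
6 | tert-butyl (1S,5S,6S)-5-methyl-6-(2-oxo-1,3-oxazolidine-3-carbonyl)cyclohex-3-ene-1-carboxylate | C[C@H]1C=CC[C@H](C(=O)OC(C)(C)C)[C@H]1C(=O)N1CCOC1=O | intermediate
7 | (1S,2S,6S)-6-(tert-butoxycarbonyl)-2-methylcyclohex-3-ene-1-carboperoxoic acid | C[C@H]1C=CC[C@H](C(=O)OC(C)(C)C)[C@H]1C(=O)OO | intermediate (not isolated)
8 | (1S,2S,6S)-6-(tert-butoxycarbonyl)-2-methylcyclohex-3-ene-1-carboxylic acid | C[C@H]1C=CC[C@H](C(=O)OC(C)(C)C)[C@H]1C(=O)O | intermediate
9 | (1S,2S,6R)-6-(tert-butoxycarbonyl)-2,6-dimethylcyclohex-3-ene-1-carboxylic acid | C[C@H]1C=CC[C@@](C)(C(=O)OC(C)(C)C)[C@H]1C(=O)O | intermediate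
10 | di-tert-butyl (1R,2S,3S)-1,3-dimethylcyclohex-4-ene-1,2-dicarboxylate | C[C@H]1C=CC[C@@](C)(C(=O)OC(C)(C)C)[C@H]1C(=O)OC(C)(C)C | intermediate
11 | di-tert-butyl (1R,2S)-1,3-dimethylcyclohex-3-ene-1,2-dicarboxylate | CC1=CCC[C@@](C)(C(=O)OC(C)(C)C)[C@H]1C(=O)OC(C)(C)C | intermediate
12 | (R)-4-[(tert-butyldimethylsilyl)oxy]cyclopent-2-en-1-one | O=C1C=C[C@H](O[Si](C)(C)C(C)(C)C)C1 | starting material
13 | di-tert-butyl (1R,2S,3S)-3-[(1S,2R)-2-[(tert-butyldimethylsilyl)oxy]-4-oxocyclopentyl]-1,3-dimethylcyclohexane-1,2-dicarboxylate | O=C1C[C@@H](O[Si](C)(C)C(C)(C)C)[C@@H](C1)[C@]1(C)CCC[C@@](C)(C(=O)OC(C)(C)C)[C@H]1C(=O)OC(C)(C)C | intermediate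
14 | di-tert-butyl (1R,2S,3S)-1,3-dimethyl-3-[(1R)-4-oxocyclopent-2-en-1-yl]cyclohexane-1,2-dicarboxylate | O=C1C=C[C@@H](C1)[C@]1(C)CCC[C@@](C)(C(=O)OC(C)(C)C)[C@H]1C(=O)OC(C)(C)C | intermediate
15 | trimethylsilyl enol ether of the conjugate adduct (silylmethyl group on C8 trans to ring A on C9; enol ether C12=C13) | C[Si](C)(C)OC1=C[C@@H](C[Si](C)(C)OC(C)C)[C@@H](C1)[C@]1(C)CCC[C@@](C)(C(=O)OC(C)(C)C)[C@H]1C(=O)OC(C)(C)C | intermediate (not isolated)
16 | di-tert-butyl (1R,2S,3S)-3-[2-{[dimethyl(propan-2-yloxy)silyl]methyl}-4-oxocyclopent-2-en-1-yl]-1,3-dimethylcyclohexane-1,2-dicarboxylate (C9 as in 14) | O=C1C=C(C[Si](C)(C)OC(C)C)[C@@H](C1)[C@]1(C)CCC[C@@](C)(C(=O)OC(C)(C)C)[C@H]1C(=O)OC(C)(C)C | intermediate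
17 | head-to-head allene photoadduct: 5-(silylmethyl)-7-methylidene-2-oxobicyclo[3.2.0]heptan-4-yl derivative, cis-fused, cyclobutane anti to ring A | O=C1[C@H]2C(=C)C[C@@]2(C[Si](C)(C)OC(C)C)[C@@H](C1)[C@]1(C)CCC[C@@](C)(C(=O)OC(C)(C)C)[C@H]1C(=O)OC(C)(C)C | intermediate
18 | 5-(hydroxymethyl)-7-methylidene-2-oxobicyclo[3.2.0]heptan-4-yl analogue of 17 | O=C1[C@H]2C(=C)C[C@@]2(CO)[C@@H](C1)[C@]1(C)CCC[C@@](C)(C(=O)OC(C)(C)C)[C@H]1C(=O)OC(C)(C)C | intermediate
19 | 5-(iodomethyl)-7-methylidene-2-oxobicyclo[3.2.0]heptan-4-yl analogue of 17 | O=C1[C@H]2C(=C)C[C@@]2(CI)[C@@H](C1)[C@]1(C)CCC[C@@](C)(C(=O)OC(C)(C)C)[C@H]1C(=O)OC(C)(C)C | intermediate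
20 | di-tert-butyl (1R,2S,3S)-3-[(1R,4S,5R)-5-formyl-7-methylidene-2-oxobicyclo[3.2.1]octan-4-yl]-1,3-dimethylcyclohexane-1,2-dicarboxylate | C=C1C[C@]2(C=O)C[C@H]1C(=O)C[C@H]2[C@]1(C)CCC[C@@](C)(C(=O)OC(C)(C)C)[C@H]1C(=O)OC(C)(C)C | intermediate
21 | (1R,2S,3S)-3-[(1R,4S,5R)-5-formyl-7-methylidene-2-oxobicyclo[3.2.1]octan-4-yl]-1,3-dimethylcyclohexane-1,2-dicarboxylic acid (CNP0320711.1) | C=C1C[C@]2(C=O)C[C@H]1C(=O)C[C@H]2[C@]1(C)CCC[C@@](C)(C(=O)O)[C@H]1C(=O)O | target

Total step count: 14. Longest linear sequence: 14 steps (1 to 21; 2, 5 and 12 enter as commercial partners).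

Steps most likely to fail

Step 13 (proposed new method). Hydrogen transfer to the ring-opened α-keto radical or to the bridgehead radical may outrun transannular closure and CO capture, and the closure may take the wrong facial sense relative to C9. The fallback uses three known reaction types, sets out from iodide 19 and rejoins the route at aldehyde 20. Reduction of 19 with Bu3SnH and AIBN in benzene at 80 °C without CO should stop after the known fragmentation of the C8–C13 bond and give the ring-opened 2,4-dimethylidene-6-oxocycloheptyl compound, cycloheptenone F1. Claisen formylation (NaH, HCO2Et, THF) at the doubly activated C13 should give the chelated hydroxymethylene ketone F2. Irradiation of F2 at 350 nm is a de Mayo reaction: the enol double bond C13=C7 and the C8=C14 alkene form a 1,5-diene, so the crossed [2+2] adduct, cyclobutanol F3, is expected. Its retro-aldol cleavage of C13–C7 in the same flask leaves the formyl group on C8 and the C13–C14 bridge, that is 20.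

Step 7. Bimolecular addition of the hindered tertiary radical may be slower than reduction or isomerisation of the olefin and reduction of the enone, and facial control at C10 may be poor. The fallback changes the radical source; it sets out from olefin 11 and rejoins at 13. Mukaiyama hydration (Mn(dpm)3 [tris(dipivaloylmethanato)manganese], PhSiH3, O2, iPrOH, 0 °C) should give the tertiary C10 alcohol F4 as a mixture of C10 epimers, which does not matter. Acylation with methyl chlorooxoacetate (Et3N, DMAP) gives the methyl oxalate F5, and CsOH·H2O in THF/H2O the cesium oxalate F6. Visible-light photoredox coupling of F6 with enone 12 (Ir[dF(CF3)ppy]2(dtbbpy)PF6, H2O, DME/DMF, blue LEDs, 60 °C) forms the same C10 radical irreversibly by double decarboxylation and should give 13 with the same facial preferences.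

Step 12. The alkoxyphosphonium intermediate may ionise with cyclobutylcarbinyl ring enlargement or elimination instead of undergoing substitution at the neopentyl carbon. The fallback makes the radical precursor by acylation instead of substitution; it sets out from alcohol 18 and rejoins at 20. Phenyl chlorothionoformate (pyridine, DMAP, CH2Cl2) should give the O-phenyl thionocarbonate F7. Barton–McCombie-type C–O homolysis of F7 (Bu3SnH, AIBN, CO 80 atm, toluene, 110 °C) then feeds the same C14 radical into the cascade of step 13.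

Further compounds
F1 | step 13 | di-tert-butyl (1R,2S,3S)-3-(2,4-dimethylidene-6-oxocycloheptyl)-1,3-dimethylcyclohexane-1,2-dicarboxylate (C9 as in 19) | O=C1CC(=C)CC(=C)[C@@H](C1)[C@]1(C)CCC[C@@](C)(C(=O)OC(C)(C)C)[C@H]1C(=O)OC(C)(C)C
F2 | step 13 | (Z)-5-(hydroxymethylidene) derivative of F1 (hydroxymethylene on C13, chelated enol) | O=C1/C(=C\O)C(=C)CC(=C)[C@@H](C1)[C@]1(C)CCC[C@@](C)(C(=O)OC(C)(C)C)[C@H]1C(=O)OC(C)(C)C
F3 | step 13 | crossed [2+2] photoadduct of F2 (cyclobutanol with bonds C7–C8 and C13–C14; C7 epimers) | C=C1C[C@]2(C3O)C[C@@]13C(=O)C[C@H]2[C@]1(C)CCC[C@@](C)(C(=O)OC(C)(C)C)[C@H]1C(=O)OC(C)(C)C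
F4 | step 7 | di-tert-butyl 3-hydroxy-1,3-dimethylcyclohexane-1,2-dicarboxylate (C4 and C5 as in 11; C10 epimers) | CC1(O)CCC[C@@](C)(C(=O)OC(C)(C)C)[C@H]1C(=O)OC(C)(C)C
F5 | step 7 | methyl oxalate of F4 | COC(=O)C(=O)OC1(C)CCC[C@@](C)(C(=O)OC(C)(C)C)[C@H]1C(=O)OC(C)(C)C
F6 | step 7 | cesium oxalate of F4 | [Cs+].[O-]C(=O)C(=O)OC1(C)CCC[C@@](C)(C(=O)OC(C)(C)C)[C@H]1C(=O)OC(C)(C)C
F7 | step 12 | O-phenyl thionocarbonate of alcohol 18 | O=C1[C@H]2C(=C)C[C@@]2(COC(=S)Oc3ccccc3)[C@@H](C1)[C@]1(C)CCC[C@@](C)(C(=O)OC(C)(C)C)[C@H]1C(=O)OC(C)(C)C
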